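**Retrosynthetic overview**
- Target ⇒ cut the ring-B C4–OH bond (sterically controlled C–H borylation, then C–B to C–O oxidation) ⇒ the ring-A ortho-hydroxy benzophenone.
- That benzophenone ⇒ cut the ring-A C2–OH bond, the key bond (ketone-directed hydroxylation of the only ortho C–H) ⇒ (5-chloro-2,4-dimethoxyphenyl)(2-methoxy-6-methylphenyl)methanone.
- That ketone ⇒ cut the ring-A aryl–carbonyl bond (Friedel–Crafts acylation) ⇒ 2-methoxy-6-methylbenzoic acid + 1-chloro-2,4-dimethoxybenzene.
- No ring is formed: ring A (chlorinated) and ring B (methyl-bearing) are bought intact; the carbonyl bridge is made first, then the ring-A hydroxyl, last the ring-B hydroxyl.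

Assumption: the target SMILES has no stereocentre and no configurationally stable axis, so the compound as drawn is the single species to be made and no stereocontrol is needed.

**Step 1**
Reactants: 1 2-methoxy-6-methylbenzoic acid; 2 1-chloro-2,4-dimethoxybenzene
Product: 4 (5-chloro-2,4-dimethoxyphenyl)(2-methoxy-6-methylphenyl)methanone, via mixed trifluoroacetic anhydride 3 (not isolated)
Conditions: TFAA (2.0 equiv), TfOH (10 mol%), CH2Cl2, 0 °C to rt
Reagents that add atoms: none
Why: Friedel–Crafts acylation through the mixed anhydride: the 2,6-disubstituted acid ionises readily to a hindered acylium ion that attacks 2 at C5, the only unhindered position para to one methoxy group and ortho to the other (C3 lies between two methoxy groups, C6 is meta to both), and the absence of a metal halide Lewis acid avoids cleavage of the ortho methyl ethers; no stereocentre is formed.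

**Step 2**
Reactants: 4 (5-chloro-2,4-dimethoxyphenyl)(2-methoxy-6-methylphenyl)methanone
Product: 5 (3-chloro-2-hydroxy-4,6-dimethoxyphenyl)(2-methoxy-6-methylphenyl)methanone
Conditions: Pd(OAc)2 (10 mol%), [2,2'-bipyridin]-6(1H)-one (12 mol%), 35% aq. H2O2 (3 equiv, slow addition), HFIP, 50 °C
Reagents that add atoms: hydrogen peroxide, OO
Why: Proposed new method: the ketone oxygen of 4 (held syn to ring-A C6–H, away from the ortho methoxy group) binds an electrophilic divalent palladium centre carrying the cooperating ligand [2,2'-bipyridin]-6(1H)-one (O=C1C=CC=C(N1)c1ccccn1), whose pyridonate oxygen removes the only ortho hydrogen of the benzophenone (ring-A C6–H, acidified by the neighbouring chlorine; both ortho positions of ring B are blocked) by concerted metalation–deprotonation to give a five-membered oxapalladacycle; H2O2, its O–O cleavage assisted by the ligand OH, oxidises this to a tetravalent aryl palladium hydroxide that forms the C–O bond by reductive elimination and releases 5 without any strongly acidic or hypervalent-iodine oxidant that would attack the electron-rich rings; the closest known reactions are ketone-directed ortho-hydroxylation of simple benzophenones with Pd or Ru catalysts and PhI(OTFA)2 or K2S2O8 in TFA/TFAA, and carboxylate-directed Pd-catalysed C–H hydroxylation with H2O2 or O2 under pyridine–pyridone ligands, and the new element is the union of a neutral ketone directing group with ligand-enabled peroxide oxidation at a hindered, chlorine-flanked C–H; no stereocentre is formed.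

**Step 3**
Reactants: 5 (3-chloro-2-hydroxy-4,6-dimethoxyphenyl)(2-methoxy-6-methylphenyl)methanone
Product: 8 (3-chloro-2-hydroxy-4,6-dimethoxyphenyl)(4-hydroxy-2-methoxy-6-methylphenyl)methanone, via O-Bpin aryl borate 6 (not isolated), via ring-B C4 boronate 7 (not isolated)
Conditions: HBpin (1.2 equiv), [Ir(OMe)(cod)]2 (3 mol%), dtbpy (6 mol%), THF, rt, 1 h; B2pin2 (1.2 equiv), 80 °C; then KHSO5 (Oxone, 2KHSO5·KHSO4·K2SO4), acetone/H2O, rt, 10 min
Reagents that add atoms: potassium peroxymonosulfate, [K+].[O-]S(=O)(=O)OO
Why: Sterically controlled iridium-catalysed aromatic C–H borylation (Miyaura–Ishiyama–Hartwig type) with one-pot oxidation of the C–B bond: once the chelated phenol is masked as its O–Bpin ester, the only aromatic C–H without an ortho substituent is C4 of ring B (ring-A C5–H lies between two methoxy groups, ring-B C3–H and C5–H are each next to OMe or CH3), so boron and then oxygen enter there, while aqueous KHSO5 leaves the hindered ketone untouched and the work-up hydrolyses both O–B bonds; no stereocentre is formed.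

**Compound list**
1 | 2-methoxy-6-methylbenzoic acid | COc1cccc(C)c1C(=O)O | starting material
2 | 1-chloro-2,4-dimethoxybenzene (4-chlororesorcinol dimethyl ether) | COc1ccc(Cl)c(OC)c1 | starting material
3 | 2-methoxy-6-methylbenzoic trifluoroacetic anhydride (mixed anhydride of 1) | COc1cccc(C)c1C(=O)OC(=O)C(F)(F)F | intermediate
4 | (5-chloro-2,4-dimethoxyphenyl)(2-methoxy-6-methylphenyl)methanone | COc1cccc(C)c1C(=O)c1cc(Cl)c(OC)cc1OC | intermediate
5 | (3-chloro-2-hydroxy-4,6-dimethoxyphenyl)(2-methoxy-6-methylphenyl)methanone | COc1cccc(C)c1C(=O)c1c(O)c(Cl)c(OC)cc1OC | intermediate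
6 | 2-[2-chloro-3,5-dimethoxy-6-(2-methoxy-6-methylbenzoyl)phenoxy]-4,4,5,5-tetramethyl-1,3,2-dioxaborolane (O-Bpin ester of 5) | COc1cccc(C)c1C(=O)c1c(OB2OC(C)(C)C(C)(C)O2)c(Cl)c(OC)cc1OC | intermediate
7 | O-Bpin ester of 5 carrying a second Bpin group on ring B at C4 (para to the carbonyl) | COc1cc(B3OC(C)(C)C(C)(C)O3)cc(C)c1C(=O)c1c(OB2OC(C)(C)C(C)(C)O2)c(Cl)c(OC)cc1OC | intermediate
8 | (3-chloro-2-hydroxy-4,6-dimethoxyphenyl)(4-hydroxy-2-methoxy-6-methylphenyl)methanone (CNP0064373.0, achiral) | COc1cc(O)cc(C)c1C(=O)c1c(O)c(Cl)c(OC)cc1OC | target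

**Count and risks**
Total step count: 3. Longest linear sequence: 3 steps (1 or 2 → 4 → 5 → 8).

Most likely to fail, in order of risk:

Step 2 (the proposed new hydroxylation). The neutral ketone may bind the ligated palladium too weakly, the chlorine-flanked C–H may resist metalation, the chelating product may inhibit the catalyst, or H2O2 in HFIP may oxidise the rings. The fallback uses known chemistry and gives up C–H oxygenation altogether. It sets out from 1 and comes back at 5. Acid 1 is converted as in step 1 into mixed anhydride 3 (TFAA, CH2Cl2, no TfOH), which is trapped by commercial 2-chloro-3,5-dimethoxyphenol to give the ester 2-chloro-3,5-dimethoxyphenyl 2-methoxy-6-methylbenzoate F1. A Fries rearrangement with TiCl4 (CH2Cl2 or 1,2-dichloroethane, rt to 60 °C) then moves the aroyl group to the only free position ortho to the phenol oxygen, which gives 5 with the oxygen already in place.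

Step 3 (borylation/oxidation in the presence of the chelating acylphenol). The O-borylated acylphenol may slow or poison the iridium catalyst, some borylation next to the ring-B methoxy group may occur, or KHSO5 may over-oxidise the bis-phenol. The fallback reverses the order of the two C–O bond formations so that the borylation meets a phenol-free ketone. It sets out from 4 and comes back at 8. Ketone 4 is borylated ([Ir(OMe)(cod)]2, dtbpy, B2pin2, THF, 80 °C) to the boronate (5-chloro-2,4-dimethoxyphenyl)[2-methoxy-6-methyl-4-(4,4,5,5-tetramethyl-1,3,2-dioxaborolan-2-yl)phenyl]methanone F2 and oxidised in the same pot with KHSO5 to the phenol (5-chloro-2,4-dimethoxyphenyl)(4-hydroxy-2-methoxy-6-methylphenyl)methanone F3. The phenol is capped with Ac2O/pyridine as 4-(5-chloro-2,4-dimethoxybenzoyl)-3-methoxy-5-methylphenyl acetate F4. F4 is ortho-hydroxylated under the conditions of step 2 to 4-(3-chloro-2-hydroxy-4,6-dimethoxybenzoyl)-3-methoxy-5-methylphenyl acetate F5. K2CO3 in MeOH at rt then removes the acetate to give 8.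

Step 1 (Friedel–Crafts acylation). The hindered acylium may react sluggishly, or trifluoroacetylation of 2 may compete. The fallback replaces electrophilic acylation by an organometallic addition and oxidation. It sets out from 2 and comes back at 4. NBS in MeCN brominates 2 at C5 to give 1-bromo-5-chloro-2,4-dimethoxybenzene F6. n-BuLi (THF, −78 °C) exchanges bromine selectively over chlorine to give (5-chloro-2,4-dimethoxyphenyl)lithium F7. Addition to commercial 2-methoxy-6-methylbenzaldehyde gives the racemic carbinol (5-chloro-2,4-dimethoxyphenyl)(2-methoxy-6-methylphenyl)methanol F8, whose stereocentre is erased when MnO2 in CH2Cl2 oxidises it to 4.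

**Further compounds**
F1 | step 2 | 2-chloro-3,5-dimethoxyphenyl 2-methoxy-6-methylbenzoate | COc1cccc(C)c1C(=O)Oc1cc(OC)cc(OC)c1Cl
F2 | step 3 | (5-chloro-2,4-dimethoxyphenyl)[2-methoxy-6-methyl-4-(4,4,5,5-tetramethyl-1,3,2-dioxaborolan-2-yl)phenyl]methanone | COc1cc(B2OC(C)(C)C(C)(C)O2)cc(C)c1C(=O)c1cc(Cl)c(OC)cc1OC
F3 | step 3 | (5-chloro-2,4-dimethoxyphenyl)(4-hydroxy-2-methoxy-6-methylphenyl)methanone | COc1cc(O)cc(C)c1C(=O)c1cc(Cl)c(OC)cc1OC
F4 | step 3 | 4-(5-chloro-2,4-dimethoxybenzoyl)-3-methoxy-5-methylphenyl acetate | COc1cc(OC(C)=O)cc(C)c1C(=O)c1cc(Cl)c(OC)cc1OC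
F5 | step 3 | 4-(3-chloro-2-hydroxy-4,6-dimethoxybenzoyl)-3-methoxy-5-methylphenyl acetate | COc1cc(OC(C)=O)cc(C)c1C(=O)c1c(O)c(Cl)c(OC)cc1OC
F6 | step 1 | 1-bromo-5-chloro-2,4-dimethoxybenzene | COc1cc(OC)c(Br)cc1Cl
F7 | step 1 | (5-chloro-2,4-dimethoxyphenyl)lithium | [Li]c1cc(Cl)c(OC)cc1OC
F8 | step 1 | (5-chloro-2,4-dimethoxyphenyl)(2-methoxy-6-methylphenyl)methanol, racemic | COc1cccc(C)c1C(O)c1cc(Cl)c(OC)cc1OC
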